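## The problem

The target **24** is the 3,7-bis(hydrogen sulfate) of a 4'-O-methylated flavonol. A resorcinol-type ring A is fused at C4a–C8a to a 4-pyranone ring C, and ring C carries a 3-hydroxy-4-methoxyphenyl ring B at C2. There is no stereocentre, so nothing has to be set or relayed; the difficulty is entirely regiochemical. Five oxygen atoms must end in four different states: sulfate at O3 and O7, free phenol at O5 and O3', methyl ether at O4'. O7 must therefore be told from O5 on ring A, and O3' from O3 and O7. The two aryl sulfate monoesters are the fragile groups: they are strong acids, are lost in acid or on warm solvolysis, and make every compound that carries them ionic, so they must come last and be followed only by neutral operations. The 4-pyranone and its enolic O3 are in addition sensitive to hard nucleophiles and strong base. The feature that opens a short path is that ring C, with O1, the C4 carbonyl, O3 and an open position at C2, is the skeleton of kojic acid. O5 and O7 are meta to each other with O5 next to the ring fusion, which is the pattern a ketene carbon (C5) and an ynol ether oxygen (C7) leave in a vinylketene–alkyne benzannulation. The future C8a of the pyranone has only one carbon neighbour (the future C4a), so ring A can close in one place only.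

## Retrosynthesis

**Sulfate and silyl group.** The two O–S bonds at O3 and O7 and the O3'–Si bond are cut first: **24** comes from the salt **23**, this from the silylated disulfate **22**, and **22** from the triol **21**. Sulfation is placed last because every earlier position would drag ionic, acid-labile intermediates through the route. The forward reaction must spare O5, which its hydrogen bond to the C4 carbonyl ensures, and O3', which stays masked as a triisopropylsilyl ether until neutral fluoride removes it.

**Benzyl ethers.** The two benzyl C–O bonds of **20** are cut to give **21**. O3 and O7 both become sulfates, so they can share one protecting group and be freed together in one neutral hydrogenolysis that leaves the silyl ether alone. O5 needs no protection at any stage.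

**Ring A.** In **20** the bonds C5–C6, C7–C8 and C4a–C5 are cut, and C8–C8a is traced to a 1,2-shift, which leads back to the pyranonyl diazo ketone **10** and benzyloxyethyne **15** through **16**, **17**, **18** and **19**. The usual cuts through ring C start from a symmetrical ring A triphenol, whose O5 and O7 then have to be distinguished. Here O5 is born as a free phenol from the ketene carbon and O7 as a benzyl ether from the alkyne. The precursors are a monocyclic pyranone and a two-carbon alkyne. The forward step needs a regioselective [2+2] addition, ring closure at pyranone C3, and light that the pyranone does not absorb.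

**Diazo ketone.** The bond between the carboxyl carbon and the diazo carbon of **10** is cut, giving the mixed anhydride **9** of acid **8** and a diazoalkane as acyl acceptor. Acid **8** is the oxidation product of the primary alcohol **7**, so the hydroxymethyl group of kojic acid becomes C5 of the flavone. The forward steps must activate the acid without chlorinating the pyranone carbonyl and oxidise the alcohol without touching the electron-rich ring B.

**Ring B.** The C2–C1' bond of **7** is cut to the bromopyranone **3** and the arylboronate **6**. This cut is preferred because the bromine of **3** sits at the one position where kojic acid **1** is nucleophilic, so **3** follows from **1** through **2** by bromination and O-benzylation without any regiochemical effort. Boronate **6** comes from 5-bromo-2-methoxyphenol **4** through its silyl ether **5**. The coupling must tolerate a base-sensitive pyranone and an aryl silyl ether.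

**Ynol ether.** The O–C(sp) bond of **15** is cut to benzyl alcohol **11** and trichloroethylene **12**, by way of the dichlorovinyl ether **13** and the acetylide **14**. This is simpler than any route through a preformed alkyne. The forward sequence must be run cold, because **15** is thermally labile.

## Roads not taken

Alternative 1: Ring A is brought in whole as an aryne, and the cut runs through O1–C8a and C4–C4a. Fluoride would release a 3,5-dialkoxybenzyne from the silyl triflate **A3**. The carboxylate of the α-alkoxycinnamic acid **A2** adds to the aryne carbon remote from the flanking acetal oxygen, and the aryl anion so formed takes the acyl group back. The aryne thus inserts into the acid C–O bond and gives the ortho-hydroxyaryl enone **A1** with every oxygen of the target in place.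
- Merits: two fragments of similar size are joined late under mild conditions. The ring B benzyl ether could be removed after sulfation by neutral hydrogenolysis, an endgame at least as gentle as the fluoride step chosen here.
- Weak points: the step closes no ring, so ring C still needs an oxa-Michael closure and a dehydrogenation. The acid is also a proton source, so plain O-arylation to the aryl ester competes with acyl migration. **A3** is itself several steps from a symmetrical triphenol, and O5 and O7 carry the same acetal.
- Comparison: this road is more convergent. The chosen plan sets against it a key step that closes ring A, puts O5 and O7 in different states at once, and starts from a pyranone already at the right oxidation level. It pays with a diazo ketone, a photochemical step and a labile ynol ether.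

Alternative 2: The cut is C3–C4 inside ring C. A triazolium-derived carbene would turn the aryl aldehyde of dialdehyde **A5** into an acyl anion equivalent, which adds to the aliphatic aldehyde in an intramolecular crossed benzoin reaction and gives the trans-dihydroflavonol **A4**.
- Merits: the step is metal-free and mild, and it avoids both diazo chemistry and light, a clear advantage in safety and scale.
- Weak points: for this target it is a detour in oxidation level. **A4** has two stereocentres the planar flavonol does not need and must be dehydrogenated afterwards. The carbene must engage the doubly ortho-substituted, donor-rich aldehyde, the poorer electrophile of the two. The α-aryl-α-aryloxy aldehyde is easily enolised and can expel the phenoxide, and the reverse chemoselectivity would give the isomeric chroman-3-one.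
- Comparison: the chosen plan has no redox correction and no enolisable aldehyde, but it cannot match the operational simplicity of an organocatalytic step.

Alternative 3: The cut is C2–C3 and O1–C8a. The lithium enolate of the trifluorophenyl ketone **A7** would be C-acylated by the ring B acid chloride **A8**. The enolate oxygen of the resulting diketone then displaces an ortho fluoride in an intramolecular SNAr reaction and gives the difluoroflavone **A6** in one pot.
- Merits: up to the flavone core this road is better than the chosen one in robustness and step economy. It uses two simple fragments and ionic chemistry of firm precedent, and ring C closes at the right oxidation level.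
- Weak points: C5 and C7 still carry fluorine, and two C–F to C–O exchanges are needed. The first alkoxide makes ring A electron-rich and slows the second. The two positions must be addressed in a defined order to keep O5 and O7 distinct. Hot alkoxide also endangers the enol acetal at O3 and the pyranone ring, which nucleophiles open at C2.
- Comparison: the chosen plan has oxygen at C5 and C7, already differentiated, from the moment ring A exists, and needs no late nucleophilic substitution on the flavone. It must concede that its key step is less certain than this cascade.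

Key step: step 9

Assumption: the target is taken as drawn, in its fully protonated bis(hydrogen sulfate) form. Aryl hydrogen sulfates are strong acids that keep only as salts, so the route carries a bis(triethylammonium) salt to the last step and releases the acid form there by cold proton exchange.

## Route

Step 1
Reactants: 1 kojic acid [5-hydroxy-2-(hydroxymethyl)-4H-pyran-4-one]
Product: 2 2-bromo-3-hydroxy-6-(hydroxymethyl)-4H-pyran-4-one (6-bromokojic acid)
Conditions: NBS, MeCN, 0 °C to rt
Reagents that add atoms: N-bromosuccinimide, O=C1CCC(=O)N1Br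
Why: Electrophilic bromination of the enolic 3-hydroxy-4-pyranone should occur at the free carbon next to the enol hydroxyl, the position at which kojic acid also undergoes Mannich and aldol substitution.

Step 2
Reactants: 2 2-bromo-3-hydroxy-6-(hydroxymethyl)-4H-pyran-4-one
Product: 3 3-(benzyloxy)-2-bromo-6-(hydroxymethyl)-4H-pyran-4-one
Conditions: BnBr, K2CO3, DMF, rt
Reagents that add atoms: benzyl bromide, BrCc1ccccc1
Why: Williamson etherification; carbonate deprotonates only the acidic enol hydroxyl, so the primary alcohol should stay free and the future O3 is benzylated.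

Step 3
Reactants: 4 5-bromo-2-methoxyphenol
Product: 5 (5-bromo-2-methoxyphenoxy)triisopropylsilane
Conditions: TIPSCl, imidazole, DMF, rt
Reagents that add atoms: chlorotriisopropylsilane, CC(C)[Si](Cl)(C(C)C)C(C)C
Why: Imidazole-mediated O-silylation of a phenol; the bulky triisopropylsilyl ether is chosen because it should survive aqueous base, oxidation and hydrogenolysis and still fall to fluoride at the end.

Step 4
Reactants: 5 (5-bromo-2-methoxyphenoxy)triisopropylsilane
Product: 6 2-[4-methoxy-3-(triisopropylsilyloxy)phenyl]-4,4,5,5-tetramethyl-1,3,2-dioxaborolane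
Conditions: B2pin2, PdCl2(dppf) (cat.), KOAc, 1,4-dioxane, 85 °C
Reagents that add atoms: bis(pinacolato)diboron, CC1(C)OB(OC1(C)C)B1OC(C)(C)C(C)(C)O1
Why: Miyaura borylation of an aryl bromide; the weak acetate base leaves the aryl silyl ether untouched.

Step 5
Reactants: 3 3-(benzyloxy)-2-bromo-6-(hydroxymethyl)-4H-pyran-4-one; 6 2-[4-methoxy-3-(triisopropylsilyloxy)phenyl]-4,4,5,5-tetramethyl-1,3,2-dioxaborolane
Product: 7 3-(benzyloxy)-6-(hydroxymethyl)-2-[4-methoxy-3-(triisopropylsilyloxy)phenyl]-4H-pyran-4-one
Conditions: Pd(PPh3)4 (cat.), K3PO4, 1,4-dioxane/H2O, 70 °C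
Reagents that add atoms: none
Why: Suzuki–Miyaura coupling; the C–Br bond of 3 is that of a vinylogous acyl bromide and should add readily to zerovalent palladium, and phosphate is mild enough for the pyranone, the free alcohol and the silyl ether.

Step 6
Reactants: 7 3-(benzyloxy)-6-(hydroxymethyl)-2-[4-methoxy-3-(triisopropylsilyloxy)phenyl]-4H-pyran-4-one
Product: 8 5-(benzyloxy)-6-[4-methoxy-3-(triisopropylsilyloxy)phenyl]-4-oxo-4H-pyran-2-carboxylic acid
Conditions: TEMPO (cat.), PhI(OAc)2, MeCN/H2O, rt
Reagents that add atoms: water, O
Why: Oxoammonium-mediated oxidation of a primary alcohol through the aldehyde hydrate to the carboxylic acid; the near-neutral medium should spare the electron-rich ring B and the benzyl and silyl ethers.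

Step 7
Reactants: 8 5-(benzyloxy)-6-[4-methoxy-3-(triisopropylsilyloxy)phenyl]-4-oxo-4H-pyran-2-carboxylic acid
Product: 10 2-diazo-1-{5-(benzyloxy)-6-[4-methoxy-3-(triisopropylsilyloxy)phenyl]-4-oxo-4H-pyran-2-yl}ethan-1-one, via mixed isobutyl carbonic anhydride 9 (not isolated)
Conditions: i-BuOCOCl, N-methylmorpholine, THF, −15 °C; then CH2N2, Et2O, −15 to 0 °C
Reagents that add atoms: diazomethane, C=[N+]=[N-]; isobutyl chloroformate, CC(C)COC(=O)Cl (its atoms remain in 9 only)
Why: Acylation of diazomethane by a mixed carbonic anhydride, the first stage of an Arndt–Eistert sequence, with attack at the more electrophilic pyranoyl carbonyl. Chlorinating agents, which could turn the 4-pyranone into a chloropyrylium salt, are avoided, and no HCl is formed that could give a chloromethyl ketone.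

Step 8
Reactants: 11 benzyl alcohol; 12 trichloroethylene
Product: 15 (benzyloxy)ethyne, via benzyl (E)-1,2-dichlorovinyl ether 13 (not isolated), via lithium (benzyloxy)ethynide 14 (not isolated)
Conditions: KH, THF, 0 °C; Cl2C=CHCl, −50 °C to rt; n-BuLi, −78 °C; H2O, −78 to 0 °C; cold work-up
Reagents that add atoms: none
Why: The alkoxide adds anti to dichloroacetylene formed in situ from 12, giving the dichlorovinyl ether 13; n-BuLi then effects elimination and chlorine–lithium exchange to acetylide 14, which is protonated. The product is kept at or below room temperature as a solution, because benzyl alkynyl ethers undergo a [3,3]-sigmatropic shift on warming.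

Step 9
Reactants: 10 2-diazo-1-{5-(benzyloxy)-6-[4-methoxy-3-(triisopropylsilyloxy)phenyl]-4-oxo-4H-pyran-2-yl}ethan-1-one; 15 (benzyloxy)ethyne
Product: 20 3,7-bis(benzyloxy)-5-hydroxy-2-[4-methoxy-3-(triisopropylsilyloxy)phenyl]-4H-chromen-4-one, via pyranonylketene 16 (not isolated), via 4-pyranonylcyclobutenone 17 (not isolated), via (E)-dienylketene 18 (not isolated), via 4aH-chromene-4,5-dione tautomer 19 (not isolated)
Conditions: 15 (3 equiv), ClCH2CH2Cl, hν (440 nm LED), 15–20 °C; then 80 °C, dark
Reagents that add atoms: none
Why: Visible light expels N2 from 10 and the pyranonyl group shifts from the carbonyl carbon to the former diazo carbon (Wolff rearrangement), which ties C8 to C8a and gives ketene 16. The polarised ynol ether 15 adds to 16 in a [2+2] cycloaddition with its nucleophilic CH terminus on the ketene carbonyl carbon, so cyclobutenone 17 holds C5–C6 and C7–C8 with the benzyloxy group on the future C7. On heating, 17 opens by reversible conrotatory 4π electrocyclic cleavage; only dienylketene 18, with the pyranone cis to the ketene, can go on, and it is drained by 6π electrocyclisation onto pyranone C3, which forms C4a–C5 and closes the six-membered carbocyclic ring A. Dienone 19 then enolises to the chelated 5-phenol 20. The closest known reaction type is the Danheiser benzannulation in its photochemical Wolff variant, established for aryl, heteroaryl and alkenyl diazo ketones with alkoxy- and siloxyalkynes; the 4-pyranone is a new substrate of that class. No stereocentre remains, since those of 17 and 19 are transient and vanish on aromatisation. Three selectivities are needed: the [2+2] regiochemistry is secured by the donor oxygen of 15, the site of ring closure by the single carbon neighbour (C3) of pyranone C2, and the choice of chromophore by 440 nm light, which the diazo ketone should absorb through its n→π* tail while the aryl pyranone and flavone 20 stay dark.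

Step 10
Reactants: 20 3,7-bis(benzyloxy)-5-hydroxy-2-[4-methoxy-3-(triisopropylsilyloxy)phenyl]-4H-chromen-4-one
Product: 21 3,5,7-trihydroxy-2-[4-methoxy-3-(triisopropylsilyloxy)phenyl]-4H-chromen-4-one
Conditions: H2 (1 atm), Pd/C, EtOAc/MeOH, rt
Reagents that add atoms: none
Why: Hydrogenolysis of both benzyl ethers in one operation; the aryl silyl ether, the methyl ether and the flavonol C2=C3 bond should be inert at atmospheric pressure.

Step 11
Reactants: 21 3,5,7-trihydroxy-2-[4-methoxy-3-(triisopropylsilyloxy)phenyl]-4H-chromen-4-one
Product: 22 bis(triethylammonium) 5-hydroxy-2-[4-methoxy-3-(triisopropylsilyloxy)phenyl]-4-oxo-4H-chromene-3,7-diyl bis(sulfate)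
Conditions: SO3·NEt3 (6 equiv), Et3N, DMF, 40 °C; size-exclusion or C18 chromatography
Reagents that add atoms: sulfur trioxide–triethylamine complex, CC[N+](CC)(CC)S(=O)(=O)[O-]
Why: O-sulfation of phenols by an SO3–amine complex; the acidic 7-OH and the enolic 3-OH should react, whereas the 5-OH, locked in a hydrogen bond to the C4 carbonyl, is unreactive under such conditions and O3' is silylated.

Step 12
Reactants: 22 bis(triethylammonium) 5-hydroxy-2-[4-methoxy-3-(triisopropylsilyloxy)phenyl]-4-oxo-4H-chromene-3,7-diyl bis(sulfate)
Product: 24 5-hydroxy-2-(3-hydroxy-4-methoxyphenyl)-4-oxo-4H-chromene-3,7-diyl bis(hydrogen sulfate), via desilylated bis(triethylammonium) disulfate 23 (not isolated)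
Conditions: NH4F, MeOH, rt; then sulfonic acid cation-exchange resin (H+ form), H2O, 0–5 °C; freeze-drying
Reagents that add atoms: none
Why: Fluoride-induced cleavage of the aryl silyl ether, driven by the Si–F bond, under neutral conditions that aryl sulfate salts tolerate. Cold cation exchange on a proton-form resin then replaces the ammonium ions by protons and should give the acid form, to be freeze-dried at once.

## Compound list

1 | kojic acid, 5-hydroxy-2-(hydroxymethyl)-4H-pyran-4-one | OCc1cc(=O)c(O)co1 | starting material
2 | 2-bromo-3-hydroxy-6-(hydroxymethyl)-4H-pyran-4-one | OCc1cc(=O)c(O)c(Br)o1 | intermediate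
3 | 3-(benzyloxy)-2-bromo-6-(hydroxymethyl)-4H-pyran-4-one | OCc1cc(=O)c(OCc2ccccc2)c(Br)o1 | intermediate
4 | 5-bromo-2-methoxyphenol | COc1ccc(Br)cc1O | starting material
5 | (5-bromo-2-methoxyphenoxy)triisopropylsilane | COc1ccc(Br)cc1O[Si](C(C)C)(C(C)C)C(C)C | intermediate
6 | 2-[4-methoxy-3-(triisopropylsilyloxy)phenyl]-4,4,5,5-tetramethyl-1,3,2-dioxaborolane | COc1ccc(B2OC(C)(C)C(C)(C)O2)cc1O[Si](C(C)C)(C(C)C)C(C)C | intermediate
7 | 3-(benzyloxy)-6-(hydroxymethyl)-2-[4-methoxy-3-(triisopropylsilyloxy)phenyl]-4H-pyran-4-one | OCc1cc(=O)c(OCc2ccccc2)c(-c2ccc(OC)c(O[Si](C(C)C)(C(C)C)C(C)C)c2)o1 | intermediate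
8 | 5-(benzyloxy)-6-[4-methoxy-3-(triisopropylsilyloxy)phenyl]-4-oxo-4H-pyran-2-carboxylic acid | OC(=O)c1cc(=O)c(OCc2ccccc2)c(-c2ccc(OC)c(O[Si](C(C)C)(C(C)C)C(C)C)c2)o1 | intermediate
9 | 5-(benzyloxy)-6-[4-methoxy-3-(triisopropylsilyloxy)phenyl]-4-oxo-4H-pyran-2-carboxylic isobutyl carbonic anhydride | CC(C)COC(=O)OC(=O)c1cc(=O)c(OCc2ccccc2)c(-c2ccc(OC)c(O[Si](C(C)C)(C(C)C)C(C)C)c2)o1 | intermediate (not isolated)
10 | 2-diazo-1-{5-(benzyloxy)-6-[4-methoxy-3-(triisopropylsilyloxy)phenyl]-4-oxo-4H-pyran-2-yl}ethan-1-one | [N-]=[N+]=CC(=O)c1cc(=O)c(OCc2ccccc2)c(-c2ccc(OC)c(O[Si](C(C)C)(C(C)C)C(C)C)c2)o1 | intermediate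
11 | benzyl alcohol | OCc1ccccc1 | starting material
12 | trichloroethylene | ClC=C(Cl)Cl | starting material
13 | benzyl (E)-1,2-dichlorovinyl ether | Cl/C=C(Cl)\OCc1ccccc1 | intermediate (not isolated)
14 | lithium (benzyloxy)ethynide | [Li]C#COCc1ccccc1 | intermediate (not isolated)
15 | (benzyloxy)ethyne | C#COCc1ccccc1 | intermediate
16 | 2-{5-(benzyloxy)-6-[4-methoxy-3-(triisopropylsilyloxy)phenyl]-4-oxo-4H-pyran-2-yl}ethen-1-one (pyranonylketene) | O=C=Cc1cc(=O)c(OCc2ccccc2)c(-c2ccc(OC)c(O[Si](C(C)C)(C(C)C)C(C)C)c2)o1 | intermediate (not isolated)
17 | 3-(benzyloxy)-4-{5-(benzyloxy)-6-[4-methoxy-3-(triisopropylsilyloxy)phenyl]-4-oxo-4H-pyran-2-yl}cyclobut-2-en-1-one (racemic) | O=C1C=C(OCc2ccccc2)C1c1cc(=O)c(OCc2ccccc2)c(-c2ccc(OC)c(O[Si](C(C)C)(C(C)C)C(C)C)c2)o1 | intermediate (not isolated)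
18 | (3E)-3-(benzyloxy)-4-{5-(benzyloxy)-6-[4-methoxy-3-(triisopropylsilyloxy)phenyl]-4-oxo-4H-pyran-2-yl}buta-1,3-dien-1-one | O=C=C/C(OCc1ccccc1)=C\c1cc(=O)c(OCc2ccccc2)c(-c2ccc(OC)c(O[Si](C(C)C)(C(C)C)C(C)C)c2)o1 | intermediate (not isolated)
19 | 3,7-bis(benzyloxy)-2-[4-methoxy-3-(triisopropylsilyloxy)phenyl]-4aH-chromene-4,5-dione (racemic keto tautomer of 20) | O=C1C=C(OCc2ccccc2)C=C2OC(-c3ccc(OC)c(O[Si](C(C)C)(C(C)C)C(C)C)c3)=C(OCc3ccccc3)C(=O)C12 | intermediate (not isolated)
20 | 3,7-bis(benzyloxy)-5-hydroxy-2-[4-methoxy-3-(triisopropylsilyloxy)phenyl]-4H-chromen-4-one | O=c1c(OCc2ccccc2)c(-c2ccc(OC)c(O[Si](C(C)C)(C(C)C)C(C)C)c2)oc2cc(OCc3ccccc3)cc(O)c12 | intermediate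
21 | 3,5,7-trihydroxy-2-[4-methoxy-3-(triisopropylsilyloxy)phenyl]-4H-chromen-4-one | O=c1c(O)c(-c2ccc(OC)c(O[Si](C(C)C)(C(C)C)C(C)C)c2)oc2cc(O)cc(O)c12 | intermediate
22 | bis(triethylammonium) 5-hydroxy-2-[4-methoxy-3-(triisopropylsilyloxy)phenyl]-4-oxo-4H-chromene-3,7-diyl bis(sulfate) | CC[NH+](CC)CC.CC[NH+](CC)CC.COc1ccc(-c2oc3cc(OS(=O)(=O)[O-])cc(O)c3c(=O)c2OS(=O)(=O)[O-])cc1O[Si](C(C)C)(C(C)C)C(C)C | intermediate
23 | bis(triethylammonium) 5-hydroxy-2-(3-hydroxy-4-methoxyphenyl)-4-oxo-4H-chromene-3,7-diyl bis(sulfate) | CC[NH+](CC)CC.CC[NH+](CC)CC.COc1ccc(-c2oc3cc(OS(=O)(=O)[O-])cc(O)c3c(=O)c2OS(=O)(=O)[O-])cc1O | intermediate (not isolated)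
24 | 5-hydroxy-2-(3-hydroxy-4-methoxyphenyl)-4-oxo-4H-chromene-3,7-diyl bis(hydrogen sulfate) | COc1ccc(-c2oc3cc(OS(=O)(=O)O)cc(O)c3c(=O)c2OS(=O)(=O)O)cc1O | target

## Step count and risks

Total step count: 12. Longest linear sequence: 9 steps (steps 1, 2, 5, 6, 7, 9, 10, 11, 12 from kojic acid 1; the branch from 4 through steps 3 and 4 is equally long).

**Step 9 (key step).** The likely failures are:
- loss of ketene 16 to dimerisation or moisture before it meets 15;
- consumption of 15 by its own [3,3] shift or polymerisation during a long irradiation;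
- slow light uptake through the weak visible band of the diazo ketone, which invites shorter wavelengths at which the aryl pyranone absorbs and can abstract hydrogen from its benzylic ether;
- ring opening of 17 that is too slow at 80 °C.

Fallback: make the same ketene in the dark by dehydrochlorination. Setting out from 10, a Wolff rearrangement catalysed by silver benzoate (AgO2CPh) with Et3N in aqueous THF (Arndt–Eistert homologation) should give {5-(benzyloxy)-6-[4-methoxy-3-(triisopropylsilyloxy)phenyl]-4-oxo-4H-pyran-2-yl}acetic acid F1. The neutral chlorinating agent 1-chloro-N,N,2-trimethylprop-1-en-1-amine converts it into {5-(benzyloxy)-6-[4-methoxy-3-(triisopropylsilyloxy)phenyl]-4-oxo-4H-pyran-2-yl}acetyl chloride F2. Slow addition of Et3N to F2 and 15 in CH2Cl2 at 0 °C releases ketene 16, which is trapped as cyclobutenone 17. The fallback rejoins the route there, and heating as in step 9 leads on to 20.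

**Step 8.** The ynol ether may be lost on concentration or warming through the [3,3]-sigmatropic shift of its benzyl group, and through hydration on acidic silica. Fallback: change the O7 protecting group and with it the alkyne. Setting out from 12, potassium tert-butoxide and then n-BuLi, in the same addition–elimination sequence, give tert-butoxyethyne F3. It has no [3,3] pathway and is volatile, so its excess can be removed before the heating stage. With 10 under the conditions of step 9 it should give 3-(benzyloxy)-7-tert-butoxy-5-hydroxy-2-[4-methoxy-3-(triisopropylsilyloxy)phenyl]-4H-chromen-4-one F4. CF3CO2H in CH2Cl2 at 0 °C removes the tert-butyl group as isobutene and gives 3-(benzyloxy)-5,7-dihydroxy-2-[4-methoxy-3-(triisopropylsilyloxy)phenyl]-4H-chromen-4-one F5. Hydrogenolysis as in step 10 returns to the route at 21.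

**Step 5.** Hydroxide or phosphate may attack the bromopyranone (addition–elimination at the bromine-bearing carbon or ring opening). The electron-rich boronate may protodeboronate, and the silyl ether may be partly lost in hot aqueous base. Fallback: a base-free Stille coupling. Setting out from 5, bromine–lithium exchange (n-BuLi, THF, −78 °C) and Bu3SnCl give tributyl[4-methoxy-3-(triisopropylsilyloxy)phenyl]stannane F6. Coupling of F6 with 3 (Pd(PPh3)4, CuI, DMF, 80 °C) returns to the route at 7.

**Step 11.** Sulfation may stop at the 7-monosulfate because the enolic O3 is hindered, or go on to O5 when forced, and the ionic mixture is hard to separate. Fallback: protected sulfate diesters. Setting out from 21, 2,2,2-trichloroethyl chlorosulfate with Et3N and DMAP in THF should give the neutral 5-hydroxy-2-[4-methoxy-3-(triisopropylsilyloxy)phenyl]-4-oxo-4H-chromene-3,7-diyl bis(2,2,2-trichloroethyl) bis(sulfate) F7, which can be purified on silica. Zn and HCO2NH4 in MeOH remove the trichloroethyl groups reductively and give bis(ammonium) 5-hydroxy-2-[4-methoxy-3-(triisopropylsilyloxy)phenyl]-4-oxo-4H-chromene-3,7-diyl bis(sulfate) F8. Under the conditions of step 12 (NH4F, then proton-form resin) F8 returns to the route at 24.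

## Further compounds

F1 | step 9 | {5-(benzyloxy)-6-[4-methoxy-3-(triisopropylsilyloxy)phenyl]-4-oxo-4H-pyran-2-yl}acetic acid | OC(=O)Cc1cc(=O)c(OCc2ccccc2)c(-c2ccc(OC)c(O[Si](C(C)C)(C(C)C)C(C)C)c2)o1
F2 | step 9 | {5-(benzyloxy)-6-[4-methoxy-3-(triisopropylsilyloxy)phenyl]-4-oxo-4H-pyran-2-yl}acetyl chloride | ClC(=O)Cc1cc(=O)c(OCc2ccccc2)c(-c2ccc(OC)c(O[Si](C(C)C)(C(C)C)C(C)C)c2)o1
F3 | step 8 | tert-butoxyethyne | C#COC(C)(C)C
F4 | step 8 | 3-(benzyloxy)-7-tert-butoxy-5-hydroxy-2-[4-methoxy-3-(triisopropylsilyloxy)phenyl]-4H-chromen-4-one | O=c1c(OCc2ccccc2)c(-c2ccc(OC)c(O[Si](C(C)C)(C(C)C)C(C)C)c2)oc2cc(OC(C)(C)C)cc(O)c12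
F5 | step 8 | 3-(benzyloxy)-5,7-dihydroxy-2-[4-methoxy-3-(triisopropylsilyloxy)phenyl]-4H-chromen-4-one | O=c1c(OCc2ccccc2)c(-c2ccc(OC)c(O[Si](C(C)C)(C(C)C)C(C)C)c2)oc2cc(O)cc(O)c12
F6 | step 5 | tributyl[4-methoxy-3-(triisopropylsilyloxy)phenyl]stannane | CCCC[Sn](CCCC)(CCCC)c1ccc(OC)c(O[Si](C(C)C)(C(C)C)C(C)C)c1
F7 | step 11 | 5-hydroxy-2-[4-methoxy-3-(triisopropylsilyloxy)phenyl]-4-oxo-4H-chromene-3,7-diyl bis(2,2,2-trichloroethyl) bis(sulfate) | COc1ccc(-c2oc3cc(OS(=O)(=O)OCC(Cl)(Cl)Cl)cc(O)c3c(=O)c2OS(=O)(=O)OCC(Cl)(Cl)Cl)cc1O[Si](C(C)C)(C(C)C)C(C)C
F8 | step 11 | bis(ammonium) 5-hydroxy-2-[4-methoxy-3-(triisopropylsilyloxy)phenyl]-4-oxo-4H-chromene-3,7-diyl bis(sulfate) | [NH4+].[NH4+].COc1ccc(-c2oc3cc(OS(=O)(=O)[O-])cc(O)c3c(=O)c2OS(=O)(=O)[O-])cc1O[Si](C(C)C)(C(C)C)C(C)C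
A1 | alternative 1 | (Z)-3-[3-(benzyloxy)-4-methoxyphenyl]-1-[2-hydroxy-4,6-bis(methoxymethoxy)phenyl]-2-(methoxymethoxy)prop-2-en-1-one | COCOc1cc(O)c(C(=O)/C(OCOC)=C/c2ccc(OC)c(OCc3ccccc3)c2)c(OCOC)c1
A2 | alternative 1 | (Z)-3-[3-(benzyloxy)-4-methoxyphenyl]-2-(methoxymethoxy)prop-2-enoic acid | COCO/C(=C\c1ccc(OC)c(OCc2ccccc2)c1)C(=O)O
A3 | alternative 1 | 2,4-bis(methoxymethoxy)-6-(trimethylsilyl)phenyl trifluoromethanesulfonate | COCOc1cc(OCOC)c(OS(=O)(=O)C(F)(F)F)c([Si](C)(C)C)c1
A4 | alternative 2 | trans-2-[3-(benzyloxy)-4-methoxyphenyl]-3-hydroxy-5,7-bis(methoxymethoxy)chroman-4-one (racemic, 2R,3R enantiomer drawn) | COc1ccc(cc1OCc1ccccc1)[C@@H]1[C@@H](O)C(=O)c2c(OCOC)cc(OCOC)cc2O1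
A5 | alternative 2 | 2-{1-[3-(benzyloxy)-4-methoxyphenyl]-2-oxoethoxy}-4,6-bis(methoxymethoxy)benzaldehyde (racemic) | COc1ccc(cc1OCc1ccccc1)C(C=O)Oc1cc(OCOC)cc(OCOC)c1C=O
A6 | alternative 3 | 2-[3-(benzyloxy)-4-methoxyphenyl]-5,7-difluoro-3-(methoxymethoxy)-4H-chromen-4-one | COCOc1c(-c2ccc(OC)c(OCc3ccccc3)c2)oc2cc(F)cc(F)c2c1=O
A7 | alternative 3 | 2-(methoxymethoxy)-1-(2,4,6-trifluorophenyl)ethan-1-one | COCOCC(=O)c1c(F)cc(F)cc1F
A8 | alternative 3 | 3-(benzyloxy)-4-methoxybenzoyl chloride | COc1ccc(C(=O)Cl)cc1OCc1ccccc1
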